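(Readings and results come from a simulation with made-up constants, and the scatter is random.)

3 questions stand on your flask, and you wanted a quick number, with the hunch that X ends it. Here is mine, as a large term plus a correction.

1. which holds at 6.0 h: what has brought the reaction to rest, or that it has not come to rest (for what has run out or reacted, a solid counts together with what of it has only dissolved) (it is still moving / X has run out first / all of D has reacted)
2. part of the D that has turned into other species by 6.0 h (what has only dissolved does not count)
3. G at 6.0 h, in percent of the D charged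

| setting | noon | winter | spring | flask |
|---|---|---|---|---|
| D | 0.42 M | 0.66 M | 0.30 M | 0.30 M |
| X | 0.70 equiv | 0.70 equiv | 0.35 equiv | 0.700 equiv |
| remark | run made earlier | run made earlier | run made earlier |  |
| time |  |  |  | 6.0 h |

| run | time / h | D / % | G / % |
|---|---|---|---|
| noon | 0.250 | 86.2 | 12.3 |
| noon | 0.667 | 64.1 | 34.4 |
| noon | 1.33 | 28.9 | 67.7 |
| noon | 2.00 | 17.7 | 71.1 |
| noon | 3.00 | 15.1 | 70.8 |
| noon | 4.00 | 16.3 | 70.1 |
| noon | 5.00 | 17.3 | 69.3 |
| winter | 0.250 | 90.3 | 9.3 |
| winter | 0.667 | 72.7 | 23.4 |
| winter | 1.33 | 51.6 | 45.4 |
| winter | 2.00 | 29.0 | 66.1 |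
| winter | 3.00 | 21.6 | 70.5 |
| winter | 4.00 | 17.5 | 71.3 |
| winter | 5.00 | 19.3 | 69.1 |
| spring | 0.417 | 68.7 | 27.7 |
| spring | 0.667 | 57.3 | 35.7 |
| spring | 1.33 | 46.8 | 36.3 |
| spring | 2.50 | 46.6 | 34.7 |
| spring | 5.00 | 45.1 | 35.3 |

(readings scatter by 1 percentage point)

- a species is counted by the D in it: one Z counts as two
- given per volume of solution although it is solid: D
- what may be going on: D <-> E; E + X -> G; 2 D -> Z
- at the start none of D is in solution
- what has only dissolved of D counts as not reacted
- the reaction counts as stopped when no species that holds the D changes by six tenths of a point or more over the second half of the time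

Your hunch holds on my reckoning. G in the noon run first climbs at 0.207 M h⁻¹, and your flask charges 0.210 M of X, so X, the limiting reagent, lasts about 1.02 h, far shorter than the 6.0 h asked. G in your flask should therefore end near 70.0%.

But D and G do not add up. In the noon run the gap reads 14.1% at 3.00 h and 13.4% at 5.00 h, flat within the scatter. I read it as the dissolved pool, the concentration of D standing in solution at rest, 0.0563 M. Your question does not count that as reacted. In your flask this pool is 18.8% of the charge, which leaves 11.2% as solid, before any Z is counted. Neither part is converted, so I commit to a conversion of 70.0%, plus a correction for Z that I cannot read from the scatter.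

The forecast agrees on X has run out first and G at 70%, but puts the conversion at 85%, higher than my figure, with D and E in your flask “about as in the noon run”.

Your flask gives X has run out first, G at 70.0% and conversion at 70.9%. At 6.00 h it holds E, the dissolved D, at 17.7%, and the correction, Z, at 0.903%.

    D ⇌ E, rate k1*(cs1 - [E]) while solid is left; crystals form when [E] > cs1 (solubility = 0.0530 M, k = 0.0750 min⁻¹)
    E + X → G (k = 9.00 L mol⁻¹ min⁻¹)
    2 D → Z (k = 4.90 × 10⁻⁴ L mol⁻¹ min⁻¹)

Now take the neighbour with 0.280 equiv of X and the same D. The pool is again 18.8% of the charge, so the reckoning leaves 53.2% as solid, before any Z is counted. That neighbour holds D at 51.0%, E at 17.7%, G at 28.0% and Z at 3.32%, a conversion of 31.3%.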